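**Retrosynthetic overview**
1. Numbering: C1 lactone C=O, C2 its CH2, C3 peroxy CH, C4 methyl-bearing lactone O-carbon, C5 ring CH2, C6 methyl-bearing peroxy carbon, C7–C15 chain. The plan rests on the C3–C4 bond shared by the 1,2-dioxane and the γ-lactone. Drawn as a C3=C4 alkene inside the dioxane, it is a peroxy enol ether (O2 on C3) that is nucleophilic at C4, the atom that must end up bonded to the lactone oxygen.
2. C4 is therefore bonded first to the electrophilic carbon C1. γ-Lactone ⇒ Baeyer–Villiger insertion of O into the C4–C1 bond (absent from the target) of a cis-fused 2,3-dioxabicyclo[4.2.0]octan-7-one ⇒ (2+2) of a 5,6-dihydro-1,2-dioxine with a chiral keteniminium ion, which makes C4–C1 and C2–C3.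
3. Dihydrodioxine ⇒ low-temperature silyl triflate/amine elimination of a 3-methoxy-1,2-dioxane ⇒ perhydrolysis (inversion at C6) of a γ,δ-epoxy aldehyde ⇒ (R)-2-methylglycidol triflate + propionate enolate (C4–C5).
4. Side chain ⇒ C7=C8 Wittig union of the C7 aldehyde with an 8-aryloctyl ylide (4-bromophenol + 1,8-dibromooctane), then diimide saturation and phenol release.
5. Ring order: 1,2-dioxane (step 4), cyclobutane (step 9), ring expansion to the γ-lactone (step 10).

Key step: step 9

Assumption 1: the sense of induction of the (2R,5R)-pyrrolidine comes from a quadrant model, not from a measured case. If the first run shows the opposite face (NOE between the C4 and C6 methyl groups absent), the equally available (2S,5S)-amine is used instead.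
Assumption 2: C3 and C4 are carried as epimer mixtures from the enolate alkylation to the elimination. This does not matter because both carbons become sp2 there.
Remark: all peroxides are handled on small scale, cold, behind a shield and without concentration to dryness.

**Step 1**
Reactants: 1 (R)-2-methylglycidol
Product: 2 [(2S)-2-methyloxiran-2-yl]methyl trifluoromethanesulfonate
Conditions: Tf2O, 2,6-lutidine, CH2Cl2, −78 °C; cold aqueous wash, used at once
Reagents that add atoms: triflic anhydride, O=S(=O)(OS(=O)(=O)C(F)(F)F)C(F)(F)F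
Why: Sulfonylation of the primary alcohol without alkoxide formation touches neither the epoxide nor its stereocentre and avoids the Payne rearrangement.

**Step 2**
Reactants: 2 [(2S)-2-methyloxiran-2-yl]methyl trifluoromethanesulfonate; 3 ethyl propionate
Product: 5 ethyl (2RS)-2-methyl-3-[(2R)-2-methyloxiran-2-yl]propanoate, via lithium enolate of ethyl propionate 4 (not isolated)
Conditions: LDA, THF, −78 °C; then 2, DMPU, −78 → −40 °C
Reagents that add atoms: none
Why: Enolate alkylation (SN2): a lithium ester enolate displaces a primary triflate at −78 °C but does not open an epoxide without a Lewis acid, so C4–C5 forms by direct substitution with the C6 configuration intact, while C4 forms as both epimers and is erased in step 7.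

**Step 3**
Reactants: 5 ethyl (2RS)-2-methyl-3-[(2R)-2-methyloxiran-2-yl]propanoate
Product: 6 (2RS)-2-methyl-3-[(2R)-2-methyloxiran-2-yl]propanal
Conditions: DIBAL-H (1.05 equiv), CH2Cl2, −78 °C; Rochelle salt
Reagents that add atoms: none
Why: Partial ester reduction with one equivalent of DIBAL-H at −78 °C stops at the aldehyde oxidation level, and a 2,2-disubstituted epoxide is not reduced at that temperature.

**Step 4**
Reactants: 6 (2RS)-2-methyl-3-[(2R)-2-methyloxiran-2-yl]propanal
Product: 8 (6S)-6-(hydroxymethyl)-4,6-dimethyl-1,2-dioxan-3-ol (epimers at C3 and C4), via open-chain hydroperoxy aldehyde 7 (not isolated)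
Conditions: anhydrous H2O2 in Et2O (ca. 10 equiv), phosphomolybdic acid (3 mol %), 0 °C → rt
Reagents that add atoms: hydrogen peroxide, OO
Why: Molybdenum-catalysed perhydrolysis of an epoxide: H2O2 opens the activated 2,2-disubstituted epoxide at its more substituted carbon C6 from the rear (borderline SN2, inversion), which sets the C6–OO stereocentre, and the tertiary hydroperoxide of 7 then adds to the C3 aldehyde (6-exo-trig) to close the 1,2-dioxane as its peroxyhemiacetal.

**Step 5**
Reactants: 8 (6S)-6-(hydroxymethyl)-4,6-dimethyl-1,2-dioxan-3-ol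
Product: 9 (6S)-6-{[(tert-butyldiphenylsilyl)oxy]methyl}-4,6-dimethyl-1,2-dioxan-3-ol
Conditions: TBDPSCl (1.1 equiv), imidazole, CH2Cl2, 0 °C
Reagents that add atoms: tert-butyl(chloro)diphenylsilane, CC(C)(C)[Si](Cl)(c1ccccc1)c1ccccc1
Why: Selective silylation: the bulky chlorosilane takes the primary C7 hydroxyl in preference to the hindered hemiacetal hydroxyl, capping C7–OH also shuts off the competing tetrahydropyranol form, and any silyl group that lands on the hemiacetal or peroxide oxygen is lost again in the methanolysis of step 6.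

**Step 6**
Reactants: 9 (6S)-6-{[(tert-butyldiphenylsilyl)oxy]methyl}-4,6-dimethyl-1,2-dioxan-3-ol
Product: 10 (6S)-6-{[(tert-butyldiphenylsilyl)oxy]methyl}-3-methoxy-4,6-dimethyl-1,2-dioxane
Conditions: MeOH, PPTS (10 mol %), 3 Å MS, CH2Cl2, 0 °C → rt
Reagents that add atoms: methanol, CO
Why: Acid-catalysed acetalisation exchanges OH for OMe at C3 without any base (which could trigger Kornblum–DeLaMare cleavage at C3–H), and the TBDPS ether withstands PPTS in methanol.

**Step 7**
Reactants: 10 (6S)-6-{[(tert-butyldiphenylsilyl)oxy]methyl}-3-methoxy-4,6-dimethyl-1,2-dioxane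
Product: 12 (6S)-6-{[(tert-butyldiphenylsilyl)oxy]methyl}-4,6-dimethyl-5,6-dihydro-1,2-dioxine (C3=C4 alkene, O2 on C3), via peroxycarbenium triflate 11 (not isolated)
Conditions: TMSOTf (1.3 equiv), i-Pr2NEt (2.0 equiv), CH2Cl2, −78 → −30 °C; cold aq NaHCO3; short Et3N-washed plug, kept as a cold CH2Cl2 solution and used at once
Reagents that add atoms: none
Why: Proposed new method: TMSOTf silylates the more basic exocyclic methoxy oxygen and expels MeOSiMe3 to give the ring peroxycarbenium ion 11, whose only β-hydrogen (C4–H) is removed by the hindered amine, so only the C3=C4 alkene can form. The closest known reaction types are the silyl triflate/amine conversion of acetals into enol ethers and the Lewis acid ionisation of 3-alkoxy-1,2-dioxanes to peroxycarbenium ions, but their combination to an isolable endocyclic alkenyl peroxide is unproven. In the half-chair of 12 the O–O bond lies close to the alkene plane and so nearly orthogonal to the π system, which should deny O–O homolysis the oxyallyl-type stabilisation that makes acyclic alkenyl peroxides short-lived.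

**Step 8**
Reactants: 13 (2R,5R)-2,5-dimethylpyrrolidine
Product: 14 1-[(2R,5R)-2,5-dimethylpyrrolidin-1-yl]ethan-1-one
Conditions: Ac2O, Et3N, CH2Cl2, 0 °C → rt
Reagents that add atoms: acetic anhydride, CC(=O)OC(C)=O
Why: N-Acylation of a secondary amine with an anhydride, in which the stereocentres take no part.

**Step 9**
Reactants: 12 (6S)-6-{[(tert-butyldiphenylsilyl)oxy]methyl}-4,6-dimethyl-5,6-dihydro-1,2-dioxine; 14 1-[(2R,5R)-2,5-dimethylpyrrolidin-1-yl]ethan-1-one
Product: 18 (1S,4S,6S)-4-{[(tert-butyldiphenylsilyl)oxy]methyl}-4,6-dimethyl-2,3-dioxabicyclo[4.2.0]octan-7-one, via triflyloxyiminium triflate 15 (not isolated), via keteniminium triflate 16 (not isolated), via cyclobutaniminium triflate 17 (not isolated)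
Conditions: 14 (2.0 equiv), Tf2O (1.8 equiv), CH2Cl2, −40 → 0 → −40 °C; then 12, then 2,4,6-collidine (2.4 equiv) dropwise, −40 → 0 °C; then sat. aq NaHCO3, CH2Cl2, rt
Reagents that add atoms: water, O
Why: Proposed new method: collidine deprotonates the triflyloxyiminium salt 15 to the keteniminium ion 16, C4 (the β-carbon of the peroxy enol ether) attacks its central carbon C1, the positive charge growing at C3 is quenched by the enamine carbon C2, and water then hydrolyses the cyclobutaniminium salt 17 to ketone 18 with release of the auxiliary. The closest known reaction type is the keteniminium–alkene (2+2) cycloaddition to cyclobutanones with C2-symmetric 2,5-dimethylpyrrolidine auxiliaries, and the orientation is that of ketene–enol ether cycloadditions to 3-alkoxycyclobutanones, but no alkenyl peroxide has served as the 2π partner. The only ring closed is the cyclobutane C1–C2–C3–C4, by an asynchronous suprafacial (2+2) in which C4–C1 leads and C2–C3 follows as a 4-exo-trig collapse onto the C3 peroxycarbenium centre, so the four-membered ring can only be cis-fused to the dioxane. C3 and C4 are thus set relative to each other by the ring alkene and the suprafacial addition, and relative to C6 by the auxiliary: on either homotopic face of 16 the (2R,5R)-pyrrolidine leaves one open quadrant, and the docking that puts the C4 methyl there, only C3–H next to the auxiliary methyl and the dioxane ring away over the CH2 terminus exposes the alkene face cis to C7. The step needs regioselectivity (C4, not C3, to C1), secured by the O2 lone pair that polarises the alkene although it is a weaker donor than an ether oxygen; facial selectivity, secured by the auxiliary because C6 offers little bias; and chemoselectivity for C=C over O–O, secured by the low basicity of peroxide oxygen and by consuming all triflic anhydride with excess amide before 12 is added. Once C4 is quaternary the C3 cation has no β-hydrogen, so proton loss cannot compete with ring closure, and the poor donor ability of the peroxy oxygen should also disfavour re-opening of the donor–acceptor cyclobutane.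

**Step 10**
Reactants: 18 (1S,4S,6S)-4-{[(tert-butyldiphenylsilyl)oxy]methyl}-4,6-dimethyl-2,3-dioxabicyclo[4.2.0]octan-7-one
Product: 19 (1S,4S,6S)-4-{[(tert-butyldiphenylsilyl)oxy]methyl}-4,6-dimethyl-2,3,7-trioxabicyclo[4.3.0]nonan-8-one
Conditions: mCPBA, NaHCO3 (buffer), CH2Cl2, 0 °C → rt
Reagents that add atoms: 3-chloroperoxybenzoic acid, OOC(=O)c1cccc(Cl)c1
Why: Baeyer–Villiger oxidation of a strained cyclobutanone: the quaternary α-carbon C4 migrates from C1 to oxygen in preference to the C2 methylene and with retention, which turns the sacrificial C4–C1 bond into C4–O–C1 and leaves C3, C4 and C6 unchanged.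

**Step 11**
Reactants: 19 (1S,4S,6S)-4-{[(tert-butyldiphenylsilyl)oxy]methyl}-4,6-dimethyl-2,3,7-trioxabicyclo[4.3.0]nonan-8-one
Product: 20 (1S,4S,6S)-4-(hydroxymethyl)-4,6-dimethyl-2,3,7-trioxabicyclo[4.3.0]nonan-8-one
Conditions: HF·pyridine, pyridine, THF, 0 °C → rt
Reagents that add atoms: none
Why: Fluoride-induced silyl ether cleavage in an acidic rather than basic medium, so the β-peroxy lactone is not opened by E1cB loss of the C3 peroxide.

**Step 12**
Reactants: 20 (1S,4S,6S)-4-(hydroxymethyl)-4,6-dimethyl-2,3,7-trioxabicyclo[4.3.0]nonan-8-one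
Product: 21 (1S,4S,6S)-4,6-dimethyl-8-oxo-2,3,7-trioxabicyclo[4.3.0]nonane-4-carbaldehyde
Conditions: Dess–Martin periodinane, NaHCO3 (buffer), CH2Cl2, 0 °C → rt
Reagents that add atoms: none
Why: Dess–Martin oxidation is neutral, leaves dialkyl peroxides alone and gives an aldehyde without α-hydrogen, which cannot epimerise.

**Step 13**
Reactants: 22 4-bromophenol
Product: 23 (4-bromophenoxy)(tert-butyl)dimethylsilane
Conditions: TBSCl, imidazole, CH2Cl2, rt
Reagents that add atoms: tert-butyl(chloro)dimethylsilane, CC(C)(C)[Si](C)(C)Cl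
Why: Standard O-silylation gives a phenol protecting group that survives Grignard and ylide chemistry and can be removed later without reductive conditions.

**Step 14**
Reactants: 23 (4-bromophenoxy)(tert-butyl)dimethylsilane; 24 1,8-dibromooctane
Product: 26 [4-(8-bromooctyl)phenoxy](tert-butyl)dimethylsilane, via aryl Grignard reagent 25 (not isolated)
Conditions: Mg, THF, reflux; then 24 (3 equiv), Li2CuCl4 (3 mol %), THF, 0 °C → rt
Reagents that add atoms: none
Why: Copper-catalysed cross-coupling of an aryl Grignard reagent with a primary alkyl bromide, in which an excess of the dibromide suppresses double coupling.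

**Step 15**
Reactants: 26 [4-(8-bromooctyl)phenoxy](tert-butyl)dimethylsilane
Product: 27 {8-[4-(tert-butyldimethylsilyloxy)phenyl]octyl}triphenylphosphonium bromide
Conditions: PPh3, MeCN, reflux
Reagents that add atoms: triphenylphosphine, c1ccc(cc1)P(c1ccccc1)c1ccccc1
Why: SN2 quaternisation of triphenylphosphine by a primary bromide.

**Step 16**
Reactants: 21 (1S,4S,6S)-4,6-dimethyl-8-oxo-2,3,7-trioxabicyclo[4.3.0]nonane-4-carbaldehyde; 27 {8-[4-(tert-butyldimethylsilyloxy)phenyl]octyl}triphenylphosphonium bromide
Product: 29 (1S,4S,6S)-4-{(Z)-9-[4-(tert-butyldimethylsilyloxy)phenyl]non-1-en-1-yl}-4,6-dimethyl-2,3,7-trioxabicyclo[4.3.0]nonan-8-one, via phosphonium ylide 28 (not isolated)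
Conditions: 27 (1.15 equiv), NaHMDS (1.1 equiv), THF, −78 → 0 °C; cooled to −78 °C and added to 21 in THF, −78 → −20 °C
Reagents that add atoms: none
Why: Wittig olefination: a non-stabilised ylide adds to the aldehyde at −78 °C far faster than it deprotonates C2 of the lactone or attacks the hindered O–O bond (α-peroxy aldehydes are known partners of such ylides), and the alkene geometry is irrelevant because the alkene is reduced next.

**Step 17**
Reactants: 29 (1S,4S,6S)-4-{(Z)-9-[4-(tert-butyldimethylsilyloxy)phenyl]non-1-en-1-yl}-4,6-dimethyl-2,3,7-trioxabicyclo[4.3.0]nonan-8-one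
Product: 30 (1S,4R,6S)-4-{9-[4-(tert-butyldimethylsilyloxy)phenyl]nonyl}-4,6-dimethyl-2,3,7-trioxabicyclo[4.3.0]nonan-8-one
Conditions: potassium azodicarboxylate (excess, in portions), AcOH, MeOH/CH2Cl2, 0 °C → rt
Reagents that add atoms: none
Why: Diimide reduction transfers H2 to the C7=C8 bond in a concerted syn fashion and leaves the O–O bond, the lactone and the aryl silyl ether untouched, whereas catalytic hydrogenation would cleave the peroxide.

**Step 18**
Reactants: 30 (1S,4R,6S)-4-{9-[4-(tert-butyldimethylsilyloxy)phenyl]nonyl}-4,6-dimethyl-2,3,7-trioxabicyclo[4.3.0]nonan-8-one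
Product: 31 plakortolide F, (3S,4S,6R) in the numbering of the overview
Conditions: TBAF, AcOH (1:1), THF, 0 °C
Reagents that add atoms: none
Why: Aryl silyl ethers are cleaved rapidly by fluoride, and the acetic acid buffer keeps fluoride and phenoxide basicity from opening the β-peroxy lactone.

**Compound list**
1 | (R)-2-methylglycidol | C[C@]1(CO1)CO | starting material
2 | [(2S)-2-methyloxiran-2-yl]methyl triflate | C[C@]1(CO1)COS(=O)(=O)C(F)(F)F | intermediate
3 | ethyl propionate | CCC(=O)OCC | starting material
4 | lithium enolate of ethyl propionate | CC=C([O-])OCC.[Li+] | intermediate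
5 | ethyl (2RS)-2-methyl-3-[(2R)-2-methyloxiran-2-yl]propanoate | CCOC(=O)C(C)C[C@]1(C)CO1 | intermediate
6 | (2RS)-2-methyl-3-[(2R)-2-methyloxiran-2-yl]propanal | O=CC(C)C[C@]1(C)CO1 | intermediate
7 | (4S)-4-hydroperoxy-5-hydroxy-2,4-dimethylpentanal | O=CC(C)C[C@@](C)(CO)OO | intermediate
8 | (6S)-6-(hydroxymethyl)-4,6-dimethyl-1,2-dioxan-3-ol | C[C@@]1(CO)CC(C)C(O)OO1 | intermediate
9 | (6S)-6-(TBDPSO-methyl)-4,6-dimethyl-1,2-dioxan-3-ol | C[C@@]1(CO[Si](c2ccccc2)(c2ccccc2)C(C)(C)C)CC(C)C(O)OO1 | intermediate
10 | (6S)-6-(TBDPSO-methyl)-3-methoxy-4,6-dimethyl-1,2-dioxane | C[C@@]1(CO[Si](c2ccccc2)(c2ccccc2)C(C)(C)C)CC(C)C(OC)OO1 | intermediate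
11 | ring peroxycarbenium triflate (C3=O2+) derived from 10 | C[C@@]1(CO[Si](c2ccccc2)(c2ccccc2)C(C)(C)C)CC(C)C=[O+]O1.[O-]S(=O)(=O)C(F)(F)F | intermediate
12 | (6S)-6-(TBDPSO-methyl)-4,6-dimethyl-5,6-dihydro-1,2-dioxine | C[C@@]1(CO[Si](c2ccccc2)(c2ccccc2)C(C)(C)C)CC(C)=COO1 | intermediate
13 | (2R,5R)-2,5-dimethylpyrrolidine | C[C@@H]1CC[C@@H](C)N1 | starting material
14 | N-acetyl-(2R,5R)-2,5-dimethylpyrrolidine | CC(=O)N1[C@H](C)CC[C@H]1C | intermediate
15 | (2R,5R)-2,5-dimethyl-1-[1-(triflyloxy)ethylidene]pyrrolidinium triflate | CC(OS(=O)(=O)C(F)(F)F)=[N+]1[C@H](C)CC[C@H]1C.[O-]S(=O)(=O)C(F)(F)F | intermediate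
16 | (2R,5R)-1-ethenylidene-2,5-dimethylpyrrolidinium triflate | C=C=[N+]1[C@H](C)CC[C@H]1C.[O-]S(=O)(=O)C(F)(F)F | intermediate
17 | cyclobutaniminium triflate (18 with C1=N+ of the auxiliary in place of C1=O) | C[C@@]1(CO[Si](c2ccccc2)(c2ccccc2)C(C)(C)C)C[C@]2(C)C(=[N+]3[C@H](C)CC[C@H]3C)C[C@@H]2OO1.[O-]S(=O)(=O)C(F)(F)F | intermediate
18 | (1S,4S,6S)-4-(TBDPSO-methyl)-4,6-dimethyl-2,3-dioxabicyclo[4.2.0]octan-7-one | C[C@@]1(CO[Si](c2ccccc2)(c2ccccc2)C(C)(C)C)C[C@]2(C)C(=O)C[C@@H]2OO1 | intermediate
19 | (1S,4S,6S)-4-(TBDPSO-methyl)-4,6-dimethyl-2,3,7-trioxabicyclo[4.3.0]nonan-8-one | C[C@@]1(CO[Si](c2ccccc2)(c2ccccc2)C(C)(C)C)C[C@]2(C)OC(=O)C[C@@H]2OO1 | intermediate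
20 | (1S,4S,6S)-4-(hydroxymethyl)-4,6-dimethyl-2,3,7-trioxabicyclo[4.3.0]nonan-8-one | C[C@@]1(CO)C[C@]2(C)OC(=O)C[C@@H]2OO1 | intermediate
21 | (1S,4S,6S)-4,6-dimethyl-8-oxo-2,3,7-trioxabicyclo[4.3.0]nonane-4-carbaldehyde | C[C@@]1(C=O)C[C@]2(C)OC(=O)C[C@@H]2OO1 | intermediate
22 | 4-bromophenol | Oc1ccc(Br)cc1 | starting material
23 | (4-bromophenoxy)(tert-butyl)dimethylsilane | CC(C)(C)[Si](C)(C)Oc1ccc(Br)cc1 | intermediate
24 | 1,8-dibromooctane | BrCCCCCCCCBr | starting material
25 | 4-(tert-butyldimethylsilyloxy)phenylmagnesium bromide | CC(C)(C)[Si](C)(C)Oc1ccc([Mg]Br)cc1 | intermediate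
26 | [4-(8-bromooctyl)phenoxy](tert-butyl)dimethylsilane | CC(C)(C)[Si](C)(C)Oc1ccc(CCCCCCCCBr)cc1 | intermediate
27 | {8-[4-(TBSO)phenyl]octyl}triphenylphosphonium bromide | CC(C)(C)[Si](C)(C)Oc1ccc(CCCCCCCC[P+](c2ccccc2)(c2ccccc2)c2ccccc2)cc1.[Br-] | intermediate
28 | {8-[4-(TBSO)phenyl]octylidene}triphenylphosphorane | CC(C)(C)[Si](C)(C)Oc1ccc(CCCCCCCC=P(c2ccccc2)(c2ccccc2)c2ccccc2)cc1 | intermediate
29 | (Z)-C7=C8 alkene, TBS-protected | C[C@@]1(/C=C\CCCCCCCc2ccc(O[Si](C)(C)C(C)(C)C)cc2)C[C@]2(C)OC(=O)C[C@@H]2OO1 | intermediate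
30 | O-TBS-plakortolide F | C[C@@]1(CCCCCCCCCc2ccc(O[Si](C)(C)C(C)(C)C)cc2)C[C@]2(C)OC(=O)C[C@@H]2OO1 | intermediate
31 | plakortolide F | C[C@@]1(CCCCCCCCCc2ccc(O)cc2)C[C@]2(C)OC(=O)C[C@@H]2OO1 | target

**Step count**
Total steps: 18. Longest linear sequence: 14 (steps 1–7, 9–12, 16–18).

**Steps most likely to fail**

**1. Step 9 (key step).**
- What may go wrong:
  - Regiochemical leakage, because the peroxy oxygen is a weak donor and C3 is the less hindered terminus.
  - Heterolysis of the O–O bond in the peroxycarbenium stage before the ring closes.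
  - Attack of a peroxide oxygen on the keteniminium carbon followed by sigmatropic O–O cleavage.
  - Insufficient facial discrimination.
- Fallback: it sets out from 12 and comes back at 19, and it uses established reaction types.
  - Oxygen is delivered to the nucleophilic C4 directly by an electrophilic oxidant instead of through C1.
  - Epoxidation of the enol ether with dimethyldioxirane in acetone at low temperature, then hydrolysis of the labile epoxide (the way glycals are oxidised), should give (6S)-6-(TBDPSO-methyl)-4,6-dimethyl-1,2-dioxane-3,4-diol F1. This is the cyclic form of an α-hydroxy aldehyde that carries the C6 hydroperoxide.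
  - Methyl (triphenylphosphoranylidene)acetate in methanol favours the Z-enoate with α-oxygenated aldehydes. After spontaneous lactonisation it should give the butenolide hydroperoxide F2.
  - Diethylamine then promotes conjugate addition of the hydroperoxide to C3. This is the established ring closure of this family of peroxylactones and can only give the cis-fused bicycle.
  - Without the auxiliary both C4 epimers form. Because C6 is fixed they are diastereomers, and 19 is separated by chromatography.

**2. Step 7.**
- What may go wrong: Lewis-acid-induced heterolysis of the O–O bond with hydride shift from C3 (Hock-type collapse to an ester), and O–O homolysis of the alkenyl peroxide during isolation.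
- Fallback: it sets out from 2 and comes back at 20, and it uses known chemistry only. (R)-Lactic acid supplies C4 with its oxygen already in place, and the peroxide ring is closed last.
  - The lithium enolate of (2R,5R)-2-tert-butyl-5-methyl-1,3-dioxolan-4-one F3 is alkylated with 2 anti to the tert-butyl group (self-regeneration of the stereocentre, overall retention) to give the quaternary dioxolanone F4.
  - DIBAL-H at −78 °C gives the lactol F5.
  - Methyl (triphenylphosphoranylidene)acetate in methanol olefinates the aldehyde form with loss of pivalaldehyde, and the Z-hydroxy enoate lactonises to the epoxy butenolide F6.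
  - Molybdenum-catalysed perhydrolysis as in step 4, now with no aldehyde nearby, gives the hydroperoxy alcohol F7.
  - Diethylamine closes the dioxane by conjugate addition of the hydroperoxide to C3, giving 20.

**3. Step 4.**
- What may go wrong:
  - Participation of the C3 carbonyl oxygen, or of the OH of its hydrogen peroxide adduct, in the epoxide opening, which leads to tetrahydrofuran formation.
  - Erosion of configuration at C6 through a carbocation-like opening.
  - Acid-induced rearrangement of the epoxide.
- Fallback: it sets out from 6 and comes back at 10. The peroxide is built on C3 first and delivered to C6 intramolecularly.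
  - Wittig methoxymethylenation (Ph3P=CHOMe) gives the enol ether F8.
  - Ozonolysis in CH2Cl2/MeOH follows. Enol ethers fragment to the formate ester and the carbonyl oxide of the alkyl-bearing carbon, which methanol traps, giving the α-methoxy hydroperoxide F9.
  - Catalytic camphorsulfonic acid then triggers 6-exo opening of the epoxide at C6 by the tethered hydroperoxide. Attack is necessarily from the rear and no free hemiacetal OH competes, so the product should be the hydroxymethyl methoxydioxane F10.
  - TBDPSCl/imidazole converts F10 into 10.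

**Further compounds**
F1 | step 9 | (6S)-6-(TBDPSO-methyl)-4,6-dimethyl-1,2-dioxane-3,4-diol (epimers at C3 and C4) | C[C@@]1(CO[Si](c2ccccc2)(c2ccccc2)C(C)(C)C)CC(C)(O)C(O)OO1
F2 | step 9 | (5S)-5-[(2S)-3-(TBDPSO)-2-hydroperoxy-2-methylpropyl]-5-methylfuran-2(5H)-one | C[C@](CO[Si](c1ccccc1)(c1ccccc1)C(C)(C)C)(OO)C[C@]1(C)OC(=O)C=C1
F3 | step 7 | (2R,5R)-2-tert-butyl-5-methyl-1,3-dioxolan-4-one | C[C@H]1O[C@@H](C(C)(C)C)OC1=O
F4 | step 7 | (2R,5S)-2-tert-butyl-5-methyl-5-{[(2R)-2-methyloxiran-2-yl]methyl}-1,3-dioxolan-4-one | C[C@@]1(C[C@]2(C)CO2)O[C@@H](C(C)(C)C)OC1=O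
F5 | step 7 | (2R,5S)-2-tert-butyl-5-methyl-5-{[(2R)-2-methyloxiran-2-yl]methyl}-1,3-dioxolan-4-ol | C[C@@]1(C[C@]2(C)CO2)O[C@@H](C(C)(C)C)OC1O
F6 | step 7 | (5S)-5-methyl-5-{[(2R)-2-methyloxiran-2-yl]methyl}furan-2(5H)-one | C[C@@]1(C[C@]2(C)CO2)OC(=O)C=C1
F7 | step 7 | (5S)-5-[(2S)-2-hydroperoxy-3-hydroxy-2-methylpropyl]-5-methylfuran-2(5H)-one | C[C@](CO)(OO)C[C@]1(C)OC(=O)C=C1
F8 | step 4 | (2R)-2-(4-methoxy-2-methylbut-3-en-1-yl)-2-methyloxirane (E/Z) | COC=CC(C)C[C@]1(C)CO1
F9 | step 4 | 1-methoxy-2-methyl-3-[(2R)-2-methyloxiran-2-yl]propyl hydroperoxide | COC(OO)C(C)C[C@]1(C)CO1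
F10 | step 4 | (6S)-6-(hydroxymethyl)-3-methoxy-4,6-dimethyl-1,2-dioxane | C[C@@]1(CO)CC(C)C(OC)OO1
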